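The earlier runs and the new flask were computed with made-up constants, and the scatter is random.

If free catalyst has two partners, substrate and impurity, and each reacts at a rate proportional to free catalyst, then dividing one rate by the other removes both the catalyst and time. What remains is a fixed ratio of logarithms: the fall in substrate over the fall in impurity.

| setting | Thursday's | Friday's | flask |
|---|---|---|---|
| substrate | 1 M | 1 M | 1.0 M |
| free catalyst | 2 mM | 2 mM | 2.0 mM |
| impurity | 2.5 mM | 3.8 mM | 2.5 mM |
| temperature | 35 °C | 30 °C | 35 °C |
| remark | the very flask that is asked about, followed so far | run made earlier |  |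
| time |  |  | 8.0 d |

| run | time / h | product / % | substrate / % |
|---|---|---|---|
| Thursday's | 10.0 | 22.3 | 79.4 |
| Thursday's | 15.0 | 20.2 | 77.4 |
| Thursday's | 25.0 | 21.6 | 77.6 |
| Thursday's | 40.0 | 21.8 | 78.3 |
| Thursday's | 72.0 | 20.6 | 76.6 |
| Thursday's | 120 | 22.5 | 78.3 |
| Friday's | 1.33 | 7.3 | 91.5 |
| Friday's | 2.50 | 9.3 | 90.7 |
| Friday's | 4.00 | 10.8 | 88.3 |
| Friday's | 6.00 | 10.2 | 90.0 |
| Friday's | 10.0 | 9.9 | 88.2 |
| Friday's | 20.0 | 10.6 | 88.7 |

(standard deviation of a reading: 1 percentage point)

- eta: at 8.0 d add substrate, 50.0% of the amount charged, then wait 8.0 d
- epsilon: at 8.0 d add free catalyst, 100% of the amount charged, then wait 8.0 d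
- delta: change nothing and wait 8.0 d more
- gamma: at 8.0 d raise the temperature by 10 K, then wait 8.0 d

- the volume of additions can be left aside
- a reading or a percentage of product counts all its forms, free or not

1. product, in percent of the substrate first charged, at 8.0 d
2. which option adds most product ("none" when 2 percentage points or less is all one gets) (eta / epsilon / delta / gamma / none)
3. product present, in percent of the substrate first charged, after eta
4. product present, in percent of the substrate first charged, after epsilon

The two amounts compared here are the charges of free catalyst and impurity. The reckoning made here assumes that one impurity removes one catalyst, and in Thursday's flask the impurity charge is 1.25 times the catalyst charge, so the reckoning has the impurity outlast the catalyst. The share of impurity left at the end is then 20.0%, and 47.4% in Friday's run.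

Thursday's readings stay flat around 21.5%, and Friday's last four average 10.4%. Reading substrate lost as product, Thursday's run gives 0.150, the selectivity factor, and Friday's run gives about the same, 0.147, though it ran colder. Friday's factor puts Thursday's flask at 21.0%.

The reckoning therefore commits to 21.5% now, and to the same after eta, delta or gamma, as Thursday's readings stay flat from 10.0 h to 120 h. With epsilon, the leftover impurity equals 25.0% of the added catalyst, so by this reckoning 75.0% of the added catalyst should survive. The wait of 8.0 d is far longer than the 1.33 h by which Friday's run reads 7.3% of product, so conversion should come close to complete.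

The forecast gives 21.7% now, 21.7% after eta and 99% after epsilon, names epsilon as best, and says new catalyst “finishes the conversion within a day”.

Thursday's flask gives 21.4% at the asked time, 21.4% after eta and >99.9% after epsilon, so epsilon is best, adding 79 percentage points.

    substrate + free catalyst → catalyst intermediate A (k = 0.116 M⁻¹ s⁻¹, Ea = 44.0 kJ mol⁻¹)
    catalyst intermediate A ⇌ catalyst intermediate B (K = 7.77, k = 0.285 s⁻¹, Ea = 77.0 kJ mol⁻¹, ΔH = −31.0 kJ mol⁻¹)
    catalyst intermediate B → free catalyst + product (k = 0.0663 s⁻¹, Ea = 86.0 kJ mol⁻¹)
    free catalyst + product ⇌ idle complex, settled at all times (K = 2.50 M⁻¹, ΔH = −72.0 kJ mol⁻¹)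
    free catalyst + impurity → spent catalyst (k = 0.776 M⁻¹ s⁻¹, Ea = 41.0 kJ mol⁻¹)
    (constants at 35 °C)

Thursday's flask keeps 20% of its impurity, and with 0.150 that share gives 21.4% of product, beside the 21.4% it holds. The neighbouring flask, charged with 0.0063 M of impurity, should keep 68.3% of it, and the same factor then gives 5.56% of product. That neighbouring flask keeps 68% of its impurity and ends with 5.55% of product.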